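**Numbering.** Abietane numbering is used throughout. Ring B is C5–C6–C7(=O)–C8–C9–C10. Ring C is the arene C8, C9, C11 (OH), C12 (OMe), C13 (isopropyl), C14 (OH). C10 carries the methyl C20 and the chain C1–C3; C5 carries the isopropenyl group C4(=C19)C18.

## The problem

The target is a 1-tetralone fused to a hexasubstituted benzene ring, so all six ring C positions must be filled with regiocontrol. The acyl carbon C7 sits on C8 between the C14 oxygen and the carbon that bears the quaternary centre, a site that no intermolecular Friedel–Crafts acylation will reach once C10 is built. There are two contiguous stereocentres, C5 (S) and C10 (S), with the isopropenyl group cis to C20. C10 is quaternary and must be set first by an enantioselective reaction; it can steer C5 only weakly, because its two exocyclic substituents (methyl and a CH2 chain) are almost the same size. C5 lies β to the ketone and cannot be corrected by epimerisation. The para-hydroquinone is oxidised by air, rapidly so in base; the 1,1-disubstituted alkene does not tolerate strong protic acid, electrophiles or hydrogenation; and three ring oxygens must end as two hydroxyls and one methyl ether. The enabling feature is the isopropenyl group on C5 next to the C6 methylene of an aryl ketone: this is what a carbonyl-ene reaction leaves when an aldehyde carbon (C6, the terminus of an aryl glyoxal on C8) bonds to the CH end of a 2-methylprop-1-enyl group on C10. The extra C6 hydroxyl is α to the C7 ketone and can be removed by electron transfer.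

## Retrosynthesis

**Ring C oxidation state (25 ⇐ 24 ⇐ 23).** Only O–CH3 bonds at C11 and C14 are cut. Hydroquinone 25 is taken back to quinone 24 and then to the trimethoxyarene acid 23. Oxidative demethylation selects the para pair C11/C14 and leaves C12 as its methyl ether, which no choice of three different protecting groups would do more simply. The last step is a reduction without base, so the hydroquinone never meets hydroxide; a final saponification would risk reoxidation.

**C3 and C6 adjustment (23 ⇐ 22 ⇐ 21).** The acid is traced to primary alcohol 22 and this to α-hydroxy ketone 21. The chain is carried as an alcohol because the organolithium chemistry at C8 tolerates an alkoxide but not an ester or acid. Oxidising it only after the C6 hydroxyl is gone avoids over-oxidation of the ketol.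

**Key disconnection (21 ⇐ 20).** The C5–C6 bond is cut and ring B opens to glyoxal 20, which has one stereocentre and no ring B. Closing C7–C8 instead would need an acyclic chain with both stereocentres already set; cutting C5–C10 would form the quaternary centre in the ring-forming step without control. The forward reaction must choose one face of the C4=C5 double bond relative to C10. The substrate bias is small, so a chelating chiral Lewis acid on the 1,2-dicarbonyl is asked to make the choice.

**C7–C8 bond (20 ⇐ 19 ⇐ 16 + 17).** The glyoxal is unmasked from keto acetal 19, made from aryl bromide 16 and methyl dimethoxyacetate 17 by bromine–lithium exchange and acylation.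
- Electrophilic acylation is ruled out: C8 is flanked by the quaternary carbon, and acid would cyclise the alkene onto the arene.
- The carbonyl cannot be installed earlier: a 2-(2-acylaryl)propanal condenses with amines to isoquinolinium salts and with acid to benzopyrylium salts.
- The forward step asks a hindered aryllithium to acylate once.

**C3–O and C4=C5 (16 ⇐ 14 ⇐ 12).** Alcohol 16 comes from diene 14 by hydroboration of the allyl group, and 14 from aldehyde 12 by isopropylidene Wittig reaction. Both are functional-group changes at positions that cannot epimerise.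

**C10–C1 bond, sets C10 (12 ⇐ 10 + 11).** The quaternary centre is cut to racemic 2-arylpropanal 10 and allyl alcohol 11. Conjugate addition to an acrylate would give the acid oxidation level directly, but enamines of α-branched aldehydes are too weak for simple acrylates and the ester would have to be reduced before the lithiation anyway. π-Allylpalladium is a competent electrophile, and the allyl group gives the chain at the alkoxide-compatible level.

**C9–C10 bond (10 ⇐ 9 ⇐ 6 + 7).** The propanal is unmasked from methoxy carbinol 9, made from bromoarene 6 and methoxyacetone 7 by deprotonation between bromine and methoxy. The bromine has two roles: it makes the last ring hydrogen (C9) acidic, and it is the later handle at C8.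

**Ring C substitution (6 ⇐ 5 ⇐ 4 ⇐ 1 + 2).** Bromide 6 comes from arene 5 by electrophilic bromination para to the C12 methoxy group. Arene 5 comes from carbinol 4 by ionic hydrogenation, and 4 from 1,2,4-trimethoxybenzene 1 and acetone 2 by lithiation between two methoxy groups. The starting materials are 1, 2, 7, 11, isopropyltriphenylphosphonium iodide 13 and 17.

## Roads not taken

**Alternative 1:** Ring B is taken from a naphthalene and the C4–C5 and C1–C10 bonds are cut. In the forward sense an isopropenyl carbanion adds to C5 of the chiral 1-naphthyloxazoline A1 and the aza-enolate is allylated at C10, giving dihydronaphthalene A2.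
- Merit: both stereocentres are set in one auxiliary-controlled operation and the trans addition fixes their relation mechanistically. This is more secure than the chosen plan, which depends on a catalyst for C5.
- Weak points: A1 is a pentasubstituted naphthalene that is long to make. Its peri methoxy group (C11) twists the oxazoline out of conjugation and the C7 methoxy group makes the ring electron-rich; both slow the addition.
- Weak points after the key step: in A2 the oxazoline carbon must be taken down to the C20 methyl at a neopentyl centre, in the presence of two alkenes.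
- Comparison: the chosen plan has C20 as a methyl from the start, builds ring C by three regiocontrolled substitutions and needs no auxiliary removal.

**Alternative 2:** Ring C is made last by cutting C8–C14. Thermolysis of the 4-hydroxycyclobutenone A3 opens it to a dienyl ketene that closes to hydroquinone A4.
- Merit: the hexasubstituted arene is assembled with unambiguous regiochemistry, and C11/C14 emerge as free hydroxyls with C12 as the methyl ether. This is better than the chosen plan, which needs an oxidative demethylation.
- Weak points: A3 needs a cyclohexenyl metal fragment that already carries C5 and C10, so the stereochemical problem is moved rather than solved.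
- Weak points after the key step: C7 in A4 is a methylene. A benzylic oxidation next to a hydroquinone and an isopropenyl group with allylic hydrogens is unlikely to be selective.
- Comparison: the chosen plan has C7 as a ketone from the moment ring B closes and sets each stereocentre in a separate catalytic step.

**Alternative 3:** Ring B is cut at C5–C10 and C6–C7. Irradiation of benzaldehyde A5 gives a hydroxy-ortho-quinodimethane that adds to dienoate A6 to give tetralol A7.
- Merit: it is the most convergent route; two bonds, ring B and the C7 oxygen arrive in one step. In step count to the bicyclic core it beats the chosen plan.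
- Weak points: the quaternary centre C10 comes from a dienol terminus whose two substituents (methyl and chain) are nearly equal, so its geometry, and with it C10 relative to C5, is uncontrolled. There is no handle on absolute configuration.
- Further weak points: A6 must react at its α,β double bond, and A7 carries a surplus C6 ester that needs oxidation and decarboxylation.
- Comparison: the chosen plan faces the same methyl-versus-chain problem only at C5, where a chelating chiral catalyst can decide it, and sets C10 alone beforehand.

Key step: step 11

**Assumption on catalyst sense.** The sense of induction of (S)-TRIP in step 6 and of [Cu((R,R)-t-Bu-box)](SbF6)2 in step 11 is taken from the parent substrates 2-phenylpropanal and glyoxylate esters. If either is reversed for these hindered substrates, the other enantiomer of that catalyst is used and nothing else changes.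

**Remark.** Glyoxal 20 is handled as its gem-diol (hydrate). TRIP is 3,3′-bis(2,4,6-triisopropylphenyl)-1,1′-binaphthyl-2,2′-diyl hydrogen phosphate; t-Bu-box is 2,2′-(propane-2,2-diyl)bis(4-tert-butyl-4,5-dihydrooxazole).

## Route

Step 1
Reactants: 1 1,2,4-trimethoxybenzene; 2 acetone
Product: 4 2-(2,3,6-trimethoxyphenyl)propan-2-ol, via (2,3,6-trimethoxyphenyl)lithium 3 (not isolated)
Conditions: n-BuLi, THF, 0 °C to rt; then 2, −78 °C to rt; H2O
Reagents that add atoms: none
Why: Directed ortho-lithiation removes the hydrogen between the two methoxy groups, the most acidic ring hydrogen, and the aryllithium adds to acetone (1,2-addition), which puts the isopropyl carbons on C13; no stereocentre.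

Step 2
Reactants: 4 2-(2,3,6-trimethoxyphenyl)propan-2-ol
Product: 5 2-isopropyl-1,3,4-trimethoxybenzene
Conditions: Et3SiH, CF3CO2H, CH2Cl2, 0 °C to rt
Reagents that add atoms: none
Why: Ionic hydrogenation: acid ionises the tertiary benzylic alcohol to a cation stabilised by two ortho methoxy groups and the silane delivers hydride.

Step 3
Reactants: 5 2-isopropyl-1,3,4-trimethoxybenzene
Product: 6 1-bromo-3-isopropyl-2,4,5-trimethoxybenzene
Conditions: NBS, MeCN, 0 °C
Reagents that add atoms: N-bromosuccinimide, O=C1CCC(=O)N1Br
Why: Electrophilic aromatic bromination; of the two free positions the one para to the C12 methoxy and ortho to the C14 methoxy (C8) is the more activated, as in formylation and halogenation of other 3-alkyl-1,2,4-trimethoxybenzenes.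

Step 4
Reactants: 6 1-bromo-3-isopropyl-2,4,5-trimethoxybenzene; 7 methoxyacetone
Product: 9 rac-2-(2-bromo-4-isopropyl-3,5,6-trimethoxyphenyl)-1-methoxypropan-2-ol, via (2-bromo-4-isopropyl-3,5,6-trimethoxyphenyl)lithium 8 (not isolated)
Conditions: LiN(i-Pr)2, THF, −78 °C; then 7, −78 to −40 °C; H2O
Reagents that add atoms: none
Why: Deprotonative ortho-lithiation between bromine and methoxy (the only ring hydrogen left, as in lithiation of 3-bromoanisole at C2), held at −78 °C so that LiBr is not lost to an aryne; addition to the chelating α-methoxy ketone gives the carbinol as a racemate, which does not matter because this centre is planarised in step 6.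

Step 5
Reactants: 9 rac-2-(2-bromo-4-isopropyl-3,5,6-trimethoxyphenyl)-1-methoxypropan-2-ol
Product: 10 rac-2-(2-bromo-4-isopropyl-3,5,6-trimethoxyphenyl)propanal
Conditions: HCO2H–H2O (9:1), 80 °C
Reagents that add atoms: water, O
Why: Acid-promoted rearrangement of a β-methoxy tertiary benzylic alcohol (semipinacol-type): ionisation to the benzylic cation, loss of a proton to the enol ether or hydride shift, then hydrolysis gives the 2-arylpropanal; the stereocentre is labile and racemic.

Step 6
Reactants: 10 rac-2-(2-bromo-4-isopropyl-3,5,6-trimethoxyphenyl)propanal; 11 allyl alcohol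
Product: 12 (2R)-2-(2-bromo-4-isopropyl-3,5,6-trimethoxyphenyl)-2-methylpent-4-enal
Conditions: Pd(PPh3)4 (3 mol%), (S)-TRIP (5 mol%), Ph2CHNH2 (40 mol%), 5 Å molecular sieves, toluene, 40 °C; then 2 M HCl
Reagents that add atoms: none
Why: Asymmetric α-allylation of an α-branched aldehyde (Tsuji–Trost allylation under combined enamine, zerovalent palladium and chiral phosphoric acid catalysis): the racemic aldehyde converges on its E-enamine with benzhydrylamine, and the π-allylpalladium cation paired with the chiral phosphate is delivered to one enamine face, which creates quaternary C10 in the R arrangement that becomes 10S; the product cannot enolise and the hindered electron-rich aryl bromide does not insert palladium at 40 °C.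

Step 7
Reactants: 12 (2R)-2-(2-bromo-4-isopropyl-3,5,6-trimethoxyphenyl)-2-methylpent-4-enal; 13 isopropyltriphenylphosphonium iodide
Product: 14 1-bromo-2-[(4S)-2,4-dimethylhepta-2,6-dien-4-yl]-5-isopropyl-3,4,6-trimethoxybenzene
Conditions: 13, n-BuLi, THF, 0 °C; then 12, 0 to 45 °C
Reagents that add atoms: none
Why: Wittig olefination with the non-stabilised isopropylidene ylide turns the non-enolisable neopentyl aldehyde into the 2-methylprop-1-enyl group (C5=C4); the phosphonium salt is kept in slight excess over n-BuLi so that the aryl bromide is not exchanged, and C10 is untouched.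

Step 8
Reactants: 14 1-bromo-2-[(4S)-2,4-dimethylhepta-2,6-dien-4-yl]-5-isopropyl-3,4,6-trimethoxybenzene
Product: 16 (4S)-4-(2-bromo-4-isopropyl-3,5,6-trimethoxyphenyl)-4,6-dimethylhept-5-en-1-ol, via B-alkyl-9-borabicyclononane 15 (not isolated)
Conditions: 9-BBN, THF, 0 °C to rt; then NaOH, H2O2, 0 °C to rt
Reagents that add atoms: hydrogen peroxide, OO
Why: Anti-Markovnikov hydroboration–oxidation; 9-BBN reacts with the monosubstituted allyl double bond far faster than with the trisubstituted neopentyl alkene and gives the primary alcohol at C3.

Step 9
Reactants: 16 (4S)-4-(2-bromo-4-isopropyl-3,5,6-trimethoxyphenyl)-4,6-dimethylhept-5-en-1-ol; 17 methyl 2,2-dimethoxyacetate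
Product: 19 1-{2-[(4S)-7-hydroxy-2,4-dimethylhept-2-en-4-yl]-5-isopropyl-3,4,6-trimethoxyphenyl}-2,2-dimethoxyethan-1-one, via C8-lithiated lithium alkoxide 18 (not isolated)
Conditions: t-BuLi (3.2 equiv), THF, −78 °C; then 17, −78 to −50 °C; H2O
Reagents that add atoms: none
Why: Bromine–lithium exchange then acyl substitution: one equivalent of t-BuLi deprotonates the hydroxyl and two effect the exchange; the C8 aryllithium adds to the ester, and the tetrahedral lithium hemiketal, chelated by an acetal oxygen and shielded by both ortho groups, survives until quench, so the ketone with the glyoxal masked as its dimethyl acetal forms without over-addition.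

Step 10
Reactants: 19 1-{2-[(4S)-7-hydroxy-2,4-dimethylhept-2-en-4-yl]-5-isopropyl-3,4,6-trimethoxyphenyl}-2,2-dimethoxyethan-1-one
Product: 20 2-{2-[(4S)-7-hydroxy-2,4-dimethylhept-2-en-4-yl]-5-isopropyl-3,4,6-trimethoxyphenyl}-2-oxoacetaldehyde
Conditions: 2 M HCl, THF, 45 °C
Reagents that add atoms: water, O
Why: Acid hydrolysis of the α-keto dimethyl acetal; in the aqueous medium the freed aldehyde is held as its gem-diol, which should keep it from attacking the alkene, and dilute acid at this temperature should not hydrate the trisubstituted double bond.

Step 11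
Reactants: 20 2-{2-[(4S)-7-hydroxy-2,4-dimethylhept-2-en-4-yl]-5-isopropyl-3,4,6-trimethoxyphenyl}-2-oxoacetaldehyde
Product: 21 (2R,3S,4S)-2-hydroxy-4-(3-hydroxypropyl)-7-isopropyl-5,6,8-trimethoxy-4-methyl-3-(prop-1-en-2-yl)-3,4-dihydronaphthalen-1(2H)-one
Conditions: [Cu((R,R)-t-Bu-box)](SbF6)2 (15 mol%), 4 Å molecular sieves, CH2Cl2, 0 °C to rt
Reagents that add atoms: none
Why: Intramolecular carbonyl-ene reaction: after the sieves take up the hydrate water, the divalent copper complex chelates both carbonyl oxygens of the aryl glyoxal, C6 bonds to C5 while a hydrogen of a C4 methyl group passes to the aldehyde oxygen through a six-centre array, and the double bond moves to C4–C19. The closest known reactions are the cyclisation of citronellal-type unsaturated aldehydes to isopulegol-type alcohols and the copper bis(oxazoline)-catalysed ene reactions of glyoxylates, aryl glyoxals and unsaturated α-keto esters. Ring B closes as a six-membered ring, 6-exo-trig at the aldehyde carbon, through a chair-like transition state in which the enophile is tethered to the alkene carbon that forms the bond. C6 (R) is set by the catalyst: in the square-planar chelate the (R,R) ligand should leave the Re face of the aldehyde open, and chelation holds the C6 oxygen equatorial. C5 (S) follows by relay: with C4 equatorial the chair gives the 5,6-trans product, which places the isopropenyl group cis to the C10 methyl group. The selectivity the step needs is between the two faces of the C4=C5 bond relative to C10; the substrate supplies only a small bias (allylic 1,3-strain favours methyl eclipsing the alkene, peri strain with the C11 methoxy group opposes it), so control is handed to the catalyst and no severe mismatch is expected. Chemoselectivity rests on two-point binding: only the 1,2-dicarbonyl chelates copper, so the free C3 hydroxyl does not compete and the aldehyde, not the hindered ketone, is the enophile. The surplus C6 hydroxyl is removed in step 12.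

Step 12
Reactants: 21 (2R,3S,4S)-2-hydroxy-4-(3-hydroxypropyl)-7-isopropyl-5,6,8-trimethoxy-4-methyl-3-(prop-1-en-2-yl)-3,4-dihydronaphthalen-1(2H)-one
Product: 22 (3S,4S)-4-(3-hydroxypropyl)-7-isopropyl-5,6,8-trimethoxy-4-methyl-3-(prop-1-en-2-yl)-3,4-dihydronaphthalen-1(2H)-one
Conditions: SmI2 (2.5 equiv), THF–MeOH, −78 °C
Reagents that add atoms: none
Why: Reductive cleavage of an α-hydroxy ketone by divalent samarium: electron transfer to the aryl ketone gives a ketyl, the second electron expels the C6 oxygen, and methanol protonates the samarium enolate at C6; C5 and C10 are not involved and the isolated alkene is inert.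

Step 13
Reactants: 22 (3S,4S)-4-(3-hydroxypropyl)-7-isopropyl-5,6,8-trimethoxy-4-methyl-3-(prop-1-en-2-yl)-3,4-dihydronaphthalen-1(2H)-one
Product: 23 3-[(1S,2S)-6-isopropyl-5,7,8-trimethoxy-1-methyl-4-oxo-2-(prop-1-en-2-yl)-1,2,3,4-tetrahydronaphthalen-1-yl]propanoic acid
Conditions: TEMPO (20 mol%), PhI(OAc)2, MeCN–H2O, rt
Reagents that add atoms: water, O
Why: Oxoammonium-mediated oxidation of the primary alcohol to the aldehyde and, through its hydrate, to the carboxylic acid; the ketone, the 1,1-disubstituted alkene and the aryl ethers should survive these near-neutral conditions, and making the acid directly avoids an ester that would need base later.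

Step 14
Reactants: 23 3-[(1S,2S)-6-isopropyl-5,7,8-trimethoxy-1-methyl-4-oxo-2-(prop-1-en-2-yl)-1,2,3,4-tetrahydronaphthalen-1-yl]propanoic acid
Product: 24 3-[(1S,2S)-6-isopropyl-7-methoxy-1-methyl-4,5,8-trioxo-2-(prop-1-en-2-yl)-1,2,3,4,5,8-hexahydronaphthalen-1-yl]propanoic acid
Conditions: (NH4)2Ce(NO3)6 (2.5 equiv), MeCN–H2O, 0 °C
Reagents that add atoms: water, O
Why: Oxidative demethylation: tetravalent cerium takes two electrons from the arene, water adds at the para pair C11 and C14 with loss of two molecules of methanol, and the 1,4-quinone forms while the C12 methoxy group, which has no para oxygen partner, is kept; this is the step that tells the three methyl ethers apart.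

Step 15
Reactants: 24 3-[(1S,2S)-6-isopropyl-7-methoxy-1-methyl-4,5,8-trioxo-2-(prop-1-en-2-yl)-1,2,3,4,5,8-hexahydronaphthalen-1-yl]propanoic acid
Product: 25 3-[(1S,2S)-5,8-dihydroxy-6-isopropyl-7-methoxy-1-methyl-4-oxo-2-(prop-1-en-2-yl)-1,2,3,4-tetrahydronaphthalen-1-yl]propanoic acid
Conditions: Na2S2O4, EtOAc–H2O, rt, N2; then 1 M HCl
Reagents that add atoms: none
Why: Two-electron reduction of the quinone to the hydroquinone by dithionite under neutral to weakly acidic conditions; doing it last and without base keeps the air-sensitive hydroquinone from reoxidising, and the C14 hydroxyl is stabilised by its hydrogen bond to the C7 ketone.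

## Compound list

1 | 1,2,4-trimethoxybenzene | COc1ccc(OC)c(OC)c1 | starting material
2 | acetone | CC(C)=O | starting material
3 | (2,3,6-trimethoxyphenyl)lithium | [Li]c1c(OC)ccc(OC)c1OC | intermediate
4 | 2-(2,3,6-trimethoxyphenyl)propan-2-ol | CC(C)(O)c1c(OC)ccc(OC)c1OC | intermediate
5 | 2-isopropyl-1,3,4-trimethoxybenzene | CC(C)c1c(OC)ccc(OC)c1OC | intermediate
6 | 1-bromo-3-isopropyl-2,4,5-trimethoxybenzene | CC(C)c1c(OC)c(Br)cc(OC)c1OC | intermediate
7 | methoxyacetone (1-methoxypropan-2-one) | COCC(C)=O | starting material
8 | (2-bromo-4-isopropyl-3,5,6-trimethoxyphenyl)lithium | CC(C)c1c(OC)c(Br)c([Li])c(OC)c1OC | intermediate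
9 | rac-2-(2-bromo-4-isopropyl-3,5,6-trimethoxyphenyl)-1-methoxypropan-2-ol | COCC(C)(O)c1c(Br)c(OC)c(C(C)C)c(OC)c1OC | intermediate
10 | rac-2-(2-bromo-4-isopropyl-3,5,6-trimethoxyphenyl)propanal | CC(C=O)c1c(Br)c(OC)c(C(C)C)c(OC)c1OC | intermediate
11 | allyl alcohol | C=CCO | starting material
12 | (2R)-2-(2-bromo-4-isopropyl-3,5,6-trimethoxyphenyl)-2-methylpent-4-enal | COc1c(OC)c(C(C)C)c(OC)c(Br)c1[C@@](C)(CC=C)C=O | intermediate
13 | isopropyltriphenylphosphonium iodide | CC(C)[P+](c1ccccc1)(c1ccccc1)c1ccccc1.[I-] | starting material
14 | 1-bromo-2-[(4S)-2,4-dimethylhepta-2,6-dien-4-yl]-5-isopropyl-3,4,6-trimethoxybenzene | COc1c(OC)c(C(C)C)c(OC)c(Br)c1[C@@](C)(CC=C)C=C(C)C | intermediate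
15 | 9-[(4S)-4-(2-bromo-4-isopropyl-3,5,6-trimethoxyphenyl)-4,6-dimethylhept-5-en-1-yl]-9-borabicyclo[3.3.1]nonane | COc1c(OC)c(C(C)C)c(OC)c(Br)c1[C@@](C)(CCCB1C2CCCC1CCC2)C=C(C)C | intermediate
16 | (4S)-4-(2-bromo-4-isopropyl-3,5,6-trimethoxyphenyl)-4,6-dimethylhept-5-en-1-ol | COc1c(OC)c(C(C)C)c(OC)c(Br)c1[C@@](C)(CCCO)C=C(C)C | intermediate
17 | methyl 2,2-dimethoxyacetate | COC(OC)C(=O)OC | starting material
18 | lithium (4S)-4-(4-isopropyl-2-lithio-3,5,6-trimethoxyphenyl)-4,6-dimethylhept-5-en-1-olate | [Li]c1c(OC)c(C(C)C)c(OC)c(OC)c1[C@@](C)(CCCO[Li])C=C(C)C | intermediate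
19 | 1-{2-[(4S)-7-hydroxy-2,4-dimethylhept-2-en-4-yl]-5-isopropyl-3,4,6-trimethoxyphenyl}-2,2-dimethoxyethan-1-one | COC(OC)C(=O)c1c(OC)c(C(C)C)c(OC)c(OC)c1[C@@](C)(CCCO)C=C(C)C | intermediate
20 | 2-{2-[(4S)-7-hydroxy-2,4-dimethylhept-2-en-4-yl]-5-isopropyl-3,4,6-trimethoxyphenyl}-2-oxoacetaldehyde | O=CC(=O)c1c(OC)c(C(C)C)c(OC)c(OC)c1[C@@](C)(CCCO)C=C(C)C | intermediate
21 | (2R,3S,4S)-2-hydroxy-4-(3-hydroxypropyl)-7-isopropyl-5,6,8-trimethoxy-4-methyl-3-(prop-1-en-2-yl)-3,4-dihydronaphthalen-1(2H)-one | C=C(C)[C@@H]1[C@@H](O)C(=O)c2c(OC)c(C(C)C)c(OC)c(OC)c2[C@@]1(C)CCCO | intermediate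
22 | (3S,4S)-4-(3-hydroxypropyl)-7-isopropyl-5,6,8-trimethoxy-4-methyl-3-(prop-1-en-2-yl)-3,4-dihydronaphthalen-1(2H)-one | C=C(C)[C@@H]1CC(=O)c2c(OC)c(C(C)C)c(OC)c(OC)c2[C@@]1(C)CCCO | intermediate
23 | 3-[(1S,2S)-6-isopropyl-5,7,8-trimethoxy-1-methyl-4-oxo-2-(prop-1-en-2-yl)-1,2,3,4-tetrahydronaphthalen-1-yl]propanoic acid | C=C(C)[C@@H]1CC(=O)c2c(OC)c(C(C)C)c(OC)c(OC)c2[C@@]1(C)CCC(=O)O | intermediate
24 | 3-[(1S,2S)-6-isopropyl-7-methoxy-1-methyl-4,5,8-trioxo-2-(prop-1-en-2-yl)-1,2,3,4,5,8-hexahydronaphthalen-1-yl]propanoic acid | C=C(C)[C@@H]1CC(=O)C2=C(C(=O)C(OC)=C(C(C)C)C2=O)[C@@]1(C)CCC(=O)O | intermediate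
25 | 3-[(1S,2S)-5,8-dihydroxy-6-isopropyl-7-methoxy-1-methyl-4-oxo-2-(prop-1-en-2-yl)-1,2,3,4-tetrahydronaphthalen-1-yl]propanoic acid | C=C(C)[C@@H]1CC(=O)c2c(O)c(C(C)C)c(OC)c(O)c2[C@@]1(C)CCC(=O)O | target

## Step count and least certain steps

Total step count: 15. Longest linear sequence: 15 steps, from 1.

**Step 11 (key step).** The most likely failure is loss of facial control at C5. The dicarbonyl sits between the C14 methoxy group and the quaternary carbon, so chelation to the copper complex may be slow. An uncatalysed or trace-acid closure would then compete, and because the substrate's own bias is small both C5 epimers would form. The fallback sets out from keto acetal 19 and closes ring B without freeing the glyoxal. MeAlCl2 in CH2Cl2 at −78 °C ionises the acetal to an α-keto oxocarbenium ion, which undergoes the same C5–C6 ene-type (Prins) closure. The product is the C6 methyl ether (2R,3S,4S)-4-(3-hydroxypropyl)-7-isopropyl-2,5,6,8-tetramethoxy-4-methyl-3-(prop-1-en-2-yl)-3,4-dihydronaphthalen-1(2H)-one F1. At this temperature there is no background reaction, the small allylic-strain preference for the wanted epimer counts for more, and the minor epimer is removed by chromatography. SmI2 then cleaves the α-methoxy ketone as in step 12 and the route is rejoined at 22.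

**Step 6.** The most likely failure is slow enamine formation and eroded enantioselectivity, because the aryl group has two ortho substituents and is twisted out of conjugation with the enamine. The fallback sets out from 10 and uses a covalently bound controller. Condensation with allyl prolinate (one enantiomer, whichever gives the R aldehyde) gives the enamine allyl 1-[2-(2-bromo-4-isopropyl-3,5,6-trimethoxyphenyl)prop-1-en-1-yl]pyrrolidine-2-carboxylate F2. Pd(PPh3)4 ionises the allyl ester, and the π-allylpalladium carboxylate ion pair returns the allyl group to the enamine carbon from the carboxylate face (Tsuji–Trost allylation with internal delivery). Aqueous acid then releases 12.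

**Step 9.** The most likely failure is protonation of the hindered aryllithium before it acylates, or acylation of the C3 alkoxide instead. The fallback sets out from 16: intermediate 18 is generated as before and trapped with the smaller and far more reactive aldehyde 2,2-dimethoxyacetaldehyde, dried before use. This gives the diol (4S)-4-[2-(1-hydroxy-2,2-dimethoxyethyl)-4-isopropyl-3,5,6-trimethoxyphenyl]-4,6-dimethylhept-5-en-1-ol F3 as a mixture of carbinol epimers. Activated MnO2 oxidises only the benzylic alcohol and returns 19.

**Step 10.** The most likely failure is that the α-keto acetal resists dilute acid, while stronger acid lets the freed glyoxal close onto the alkene without stereocontrol or hydrates the alkene. The fallback is a non-hydrolytic unmasking. Intermediate 18, made from 16, is acylated with 2-chloro-N-methoxy-N-methylacetamide to the chloromethyl ketone 2-chloro-1-{2-[(4S)-7-hydroxy-2,4-dimethylhept-2-en-4-yl]-5-isopropyl-3,4,6-trimethoxyphenyl}ethan-1-one F4. Kornblum oxidation (NaI, NaHCO3, DMSO, 40 °C) then gives 20 under weakly basic conditions.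

**Step 14.** The most likely failure is oxidation across the C11/C12 pair to an ortho-quinone, or attack of the oxidant on the isopropenyl group. The fallback sets out from 23. BCl3 at −78 °C removes only the C14 methyl ether, helped by chelation to the C7 ketone, and gives the phenol 3-[(1S,2S)-5-hydroxy-6-isopropyl-7,8-dimethoxy-1-methyl-4-oxo-2-(prop-1-en-2-yl)-1,2,3,4-tetrahydronaphthalen-1-yl]propanoic acid F5. PhI(OAc)2 in aqueous MeCN oxidises this para-methoxyphenol regiospecifically to quinone 24.

## Further compounds

F1 | step 11 | (2R,3S,4S)-4-(3-hydroxypropyl)-7-isopropyl-2,5,6,8-tetramethoxy-4-methyl-3-(prop-1-en-2-yl)-3,4-dihydronaphthalen-1(2H)-one | C=C(C)[C@@H]1[C@@H](OC)C(=O)c2c(OC)c(C(C)C)c(OC)c(OC)c2[C@@]1(C)CCCO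
F2 | step 6 | allyl 1-[2-(2-bromo-4-isopropyl-3,5,6-trimethoxyphenyl)prop-1-en-1-yl]pyrrolidine-2-carboxylate (one enantiomer; proline stereocentre left unspecified in the SMILES) | C=CCOC(=O)C1CCCN1C=C(C)c1c(Br)c(OC)c(C(C)C)c(OC)c1OC
F3 | step 9 | (4S)-4-[2-(1-hydroxy-2,2-dimethoxyethyl)-4-isopropyl-3,5,6-trimethoxyphenyl]-4,6-dimethylhept-5-en-1-ol | COC(OC)C(O)c1c(OC)c(C(C)C)c(OC)c(OC)c1[C@@](C)(CCCO)C=C(C)C
F4 | step 10 | 2-chloro-1-{2-[(4S)-7-hydroxy-2,4-dimethylhept-2-en-4-yl]-5-isopropyl-3,4,6-trimethoxyphenyl}ethan-1-one | ClCC(=O)c1c(OC)c(C(C)C)c(OC)c(OC)c1[C@@](C)(CCCO)C=C(C)C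
F5 | step 14 | 3-[(1S,2S)-5-hydroxy-6-isopropyl-7,8-dimethoxy-1-methyl-4-oxo-2-(prop-1-en-2-yl)-1,2,3,4-tetrahydronaphthalen-1-yl]propanoic acid | C=C(C)[C@@H]1CC(=O)c2c(O)c(C(C)C)c(OC)c(OC)c2[C@@]1(C)CCC(=O)O
A1 | alternative 1 | (4R)-4-tert-butyl-2-(6-isopropyl-4,5,7,8-tetramethoxynaphthalen-1-yl)-4,5-dihydrooxazole | CC(C)(C)[C@@H]1COC(=N1)c3ccc(OC)c2c(OC)c(C(C)C)c(OC)c(OC)c23
A2 | alternative 1 | 1,2-dihydronaphthalene with C5 isopropenyl, C10 allyl and (4R)-4-tert-butyloxazoline, C7 enol ether | CC(C)(C)[C@@H]1COC(=N1)[C@]3(CC=C)[C@H](C(C)=C)C=C(OC)c2c(OC)c(C(C)C)c(OC)c(OC)c23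
A3 | alternative 2 | 4-hydroxy-2-isopropyl-3-methoxy-4-(cyclohex-1-enyl)cyclobut-2-en-1-one bearing C5 isopropenyl and C10 methyl and 3-(tert-butyldimethylsilyloxy)propyl on the cyclohexene | O=C1C(C(C)C)=C(OC)C1(O)C2=CCC[C@@H](C(C)=C)[C@]2(C)CCCO[Si](C)(C)C(C)(C)C
A4 | alternative 2 | ring B–ring C hydroquinone with C7 methylene and silyl-protected C3 alcohol | Oc1c(C(C)C)c(OC)c(O)c2c1CC[C@@H](C(C)=C)[C@]2(C)CCCO[Si](C)(C)C(C)(C)C
A5 | alternative 3 | methyl 4-(2-formyl-4-isopropyl-3,5,6-trimethoxyphenyl)pentanoate | O=Cc1c(OC)c(C(C)C)c(OC)c(OC)c1C(C)CCC(=O)OC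
A6 | alternative 3 | methyl (2E)-4-methylpenta-2,4-dienoate | C=C(C)/C=C/C(=O)OC
A7 | alternative 3 | 1-hydroxytetralin with C6 methyl ester, C5 isopropenyl and quaternary C10 | C=C(C)[C@@H]1[C@@H](C(=O)OC)[C@@H](O)c2c(OC)c(C(C)C)c(OC)c(OC)c2[C@@]1(C)CCC(=O)OC
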